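**Plan**
1. The three MOM ethers come off last. Before that, the pyranone ring is cut at O1–C2 and at C4–C4a, giving a cinnamoyl N-methoxy-N-methylamide (B ring plus C2–C3–C4) and a brominated resorcinol (A ring, O1/O7 free, O5/O8 as MOM ethers).
2. Enabling feature: the A ring (C4a–C8a) is a 1,2,3,5-tetraoxygenated benzene in which O5 and O8 are para (a masked hydroquinone) and O1 and O7 flank C8. With O5/O8 protected the building block has a twofold axis through C5 and C8, so C4a and C6 are the same position, and after C-acylation the only free hydroxyl next to the ketone is O1. Only the 5,7,8 pattern can form.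
3. Forward: the A ring comes from 3,5-bis(benzyloxy)phenol (para-oxidation to the quinone brings in O8; reduction, MOM, debenzylation, bromination). The B ring comes from 3-bromo-4-hydroxybenzaldehyde (MOM, Negishi coupling for the C5 chain, Horner–Wadsworth–Emmons for C2–C4).
4. The halves are joined in the key step: Br/Li exchange, C-acylation (C4–C4a) and, in the same flask, catalytic 6-endo-trig oxa-Michael closure (O1–C2). The pyranone is the only ring that is built.
5. Stereochemistry: C2 (S) is set in this ring closure by a cinchona-derived bifunctional catalyst and is kept by an aprotic, base-free deprotection.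

Key step: step 8

Assumption: the sense of induction of the cinchona-derived thiourea in step 8 cannot be assigned with certainty beforehand; the pseudo-enantiomer (quinine- or quinidine-derived) that gives (2S) is the one used.

Step 1
Reactants: 1 3,5-bis(benzyloxy)phenol
Product: 2 2,6-bis(benzyloxy)cyclohexa-2,5-diene-1,4-dione
Conditions: K2NO(SO3)2 (2.2 equiv), aq. KH2PO4, acetone/H2O, 0 °C → rt
Reagents that add atoms: potassium nitrosodisulfonate, [K+].[K+].[O]N(S(=O)(=O)[O-])S(=O)(=O)[O-]
Why: Teuber oxidation of a phenol with a free para position gives the p-quinone, so the new oxygen (later O8) enters between the two benzyloxy groups, para to the oxygen that becomes O5.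

Step 2
Reactants: 2 2,6-bis(benzyloxy)cyclohexa-2,5-diene-1,4-dione
Product: 4 1,3-bis(benzyloxy)-2,5-bis(methoxymethoxy)benzene, via hydroquinone 3 (not isolated)
Conditions: Na2S2O4, EtOAc/H2O, rt; then NaH, MOMCl, DMF, 0 °C → rt (argon)
Reagents that add atoms: chloromethyl methyl ether, COCCl
Why: Dithionite reduction of the quinone and immediate Williamson-type acetalisation of the air-sensitive hydroquinone should cap both para-related oxygens (O5, O8) in one protecting operation.

Step 3
Reactants: 4 1,3-bis(benzyloxy)-2,5-bis(methoxymethoxy)benzene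
Product: 5 2,5-bis(methoxymethoxy)benzene-1,3-diol
Conditions: H2 (1 atm), 10% Pd/C, EtOAc/MeOH, rt
Reagents that add atoms: none
Why: Hydrogenolysis of benzyl aryl ethers leaves MOM acetals intact and should free the two equivalent hydroxyls (later O1 and O7).

Step 4
Reactants: 5 2,5-bis(methoxymethoxy)benzene-1,3-diol
Product: 6 4-bromo-2,5-bis(methoxymethoxy)benzene-1,3-diol
Conditions: NBS (1.0 equiv), CH2Cl2, −78 °C
Reagents that add atoms: N-bromosuccinimide, O=C1CCC(=O)N1Br
Why: Electrophilic aromatic bromination; the two open ring positions are equivalent and each is ortho/para to both free hydroxyls, so one equivalent at low temperature should give a single monobromide that marks the future C4a.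

Step 5
Reactants: 7 3-bromo-4-hydroxybenzaldehyde
Product: 8 3-bromo-4-(methoxymethoxy)benzaldehyde
Conditions: NaH, MOMCl, THF/DMF, 0 °C → rt
Reagents that add atoms: chloromethyl methyl ether, COCCl
Why: O-Alkylation of the acidic para-formyl phenoxide (acetal protection) should be clean, and the MOM ether tolerates the organozinc, phosphonate-anion and organolithium steps that follow.

Step 6
Reactants: 8 3-bromo-4-(methoxymethoxy)benzaldehyde; 9 4-bromo-2-methylbut-1-ene
Product: 11 4-(methoxymethoxy)-3-(3-methylbut-3-en-1-yl)benzaldehyde, via alkylzinc bromide 10 (not isolated)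
Conditions: 9, Zn dust, LiCl, THF, 40 °C; then 8, Pd(OAc)2 (2 mol%), SPhos (4 mol%), THF, rt
Reagents that add atoms: none
Why: Negishi sp3–sp2 coupling; the primary alkylzinc halide tolerates the aldehyde, and the biarylphosphine ligand favours reductive elimination over β-hydride elimination, so the 1,1-disubstituted alkene should arrive unisomerised.

Step 7
Reactants: 11 4-(methoxymethoxy)-3-(3-methylbut-3-en-1-yl)benzaldehyde
Product: 12 (2E)-N-methoxy-3-[4-(methoxymethoxy)-3-(3-methylbut-3-en-1-yl)phenyl]-N-methylprop-2-enamide
Conditions: (EtO)2P(O)CH2C(O)N(OMe)Me, NaH, THF, 0 °C → rt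
Reagents that add atoms: diethyl [2-[methoxy(methyl)amino]-2-oxoethyl]phosphonate, CCOP(=O)(OCC)CC(=O)N(C)OC
Why: Horner–Wadsworth–Emmons olefination with a stabilised phosphonate should give the (E)-enamide, which is the C2–C3–C4 unit in an acylating form that cannot over-add.

Step 8
Reactants: 6 4-bromo-2,5-bis(methoxymethoxy)benzene-1,3-diol; 12 (2E)-N-methoxy-3-[4-(methoxymethoxy)-3-(3-methylbut-3-en-1-yl)phenyl]-N-methylprop-2-enamide
Product: 16 (2S)-7-hydroxy-5,8-bis(methoxymethoxy)-2-[4-(methoxymethoxy)-3-(3-methylbut-3-en-1-yl)phenyl]-2,3-dihydro-4H-chromen-4-one, via trilithiated arene 13 (not isolated), via lithium hemiaminal 14 (not isolated), via chalcone 15 (not isolated)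
Conditions: 6, MeLi (2.0 equiv), THF, −78 → 0 °C; t-BuLi (2.0 equiv), −78 °C; 12 (0.9 equiv), −78 → −20 °C; AcOH, −78 °C, pH 7 wash, solvent switch to toluene (15 not purified); 9-amino-9-deoxy-epi-cinchona 3,5-bis(trifluoromethyl)phenyl thiourea (10 mol%), toluene, 0 °C
Reagents that add atoms: none
Why: Deprotonation of both hydroxyls and bromine–lithium exchange give aryllithium 13, whose 1,2-addition to the N-methoxy-N-methylamide stops at the chelated hemiaminal 14 (Weinreb ketone synthesis, as known for lithiated bromophenoxides), so that acidification releases the 2′-hydroxychalcone 15 with the new C4–C4a bond and without over-addition or conjugate addition. The chiral bifunctional thiourea then closes the pyranone ring by a 6-endo-trig intramolecular oxa-Michael addition of the 2′-OH to the (E)-enone (O1–C2); the closest known reaction type is the chiral-base-catalysed cyclisation of 2′-hydroxychalcones to flavanones. The single new stereocentre C2 is controlled by the catalyst: the thiourea N–H bonds hold the C4 carbonyl while the quinuclidine nitrogen, as general base, delivers the phenol oxygen to one enantiotopic face of C2. Regioselectivity needs no extra control element, because both ring C–H positions of the A-ring building block are equivalent and, with O5 masked as a MOM ether, the only free hydroxyl ortho to the ketone is the one flanked by the 8-oxygen. Enantioselectivity must be kinetic, which the neutral, non-polar, low-temperature second stage should secure, helped by the 6′-alkoxy group, which twists the ketone out of the A-ring plane and favours closure over re-opening.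

Step 9
Reactants: 16 (2S)-7-hydroxy-5,8-bis(methoxymethoxy)-2-[4-(methoxymethoxy)-3-(3-methylbut-3-en-1-yl)phenyl]-2,3-dihydro-4H-chromen-4-one
Product: 17 (2S)-5,7,8-trihydroxy-2-[4-hydroxy-3-(3-methylbut-3-en-1-yl)phenyl]-2,3-dihydro-4H-chromen-4-one
Conditions: TMSOTf, 2,2′-bipyridyl, CH2Cl2/MeCN, 0 °C → rt; then H2O, rt (argon, degassed solvents)
Reagents that add atoms: none
Why: Lewis-acid-mediated cleavage of aromatic MOM acetals with a bipyridyl-buffered silyl triflate goes through the aryl silyl ethers, which water hydrolyses; no protic acid strong enough to protonate the 1,1-disubstituted alkene and no base able to open the ring at C2 is present, so the (2S) centre should be kept.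

**Compound list**
1 | 3,5-bis(benzyloxy)phenol | Oc1cc(OCc2ccccc2)cc(OCc2ccccc2)c1 | starting material
2 | 2,6-bis(benzyloxy)cyclohexa-2,5-diene-1,4-dione | O=C1C=C(OCc2ccccc2)C(=O)C(OCc2ccccc2)=C1 | intermediate
3 | 2,6-bis(benzyloxy)benzene-1,4-diol | Oc1cc(OCc2ccccc2)c(O)c(OCc2ccccc2)c1 | intermediate
4 | 1,3-bis(benzyloxy)-2,5-bis(methoxymethoxy)benzene | COCOc1cc(OCc2ccccc2)c(OCOC)c(OCc2ccccc2)c1 | intermediate
5 | 2,5-bis(methoxymethoxy)benzene-1,3-diol | COCOc1cc(O)c(OCOC)c(O)c1 | intermediate
6 | 4-bromo-2,5-bis(methoxymethoxy)benzene-1,3-diol | COCOc1cc(O)c(OCOC)c(O)c1Br | intermediate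
7 | 3-bromo-4-hydroxybenzaldehyde | O=Cc1ccc(O)c(Br)c1 | starting material
8 | 3-bromo-4-(methoxymethoxy)benzaldehyde | O=Cc1ccc(OCOC)c(Br)c1 | intermediate
9 | 4-bromo-2-methylbut-1-ene | C=C(C)CCBr | starting material
10 | (3-methylbut-3-en-1-yl)zinc bromide | C=C(C)CC[Zn]Br | intermediate
11 | 4-(methoxymethoxy)-3-(3-methylbut-3-en-1-yl)benzaldehyde | O=Cc1ccc(OCOC)c(CCC(C)=C)c1 | intermediate
12 | (2E)-N-methoxy-3-[4-(methoxymethoxy)-3-(3-methylbut-3-en-1-yl)phenyl]-N-methylprop-2-enamide | CON(C)C(=O)/C=C/c1ccc(OCOC)c(CCC(C)=C)c1 | intermediate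
13 | 2,4-bis(lithiooxy)-3,6-bis(methoxymethoxy)phenyllithium | [Li]c1c(O[Li])c(OCOC)c(O[Li])cc1OCOC | intermediate
14 | trilithium salt of the tetrahedral adduct, (2E)-1-[2,4-bis(lithiooxy)-3,6-bis(methoxymethoxy)phenyl]-1-(lithiooxy)-1-[methoxy(methyl)amino]-3-[4-(methoxymethoxy)-3-(3-methylbut-3-en-1-yl)phenyl]prop-2-ene | [Li]OC(/C=C/c1ccc(OCOC)c(CCC(C)=C)c1)(N(C)OC)c1c(O[Li])c(OCOC)c(O[Li])cc1OCOC | intermediate
15 | (2E)-1-[2,4-dihydroxy-3,6-bis(methoxymethoxy)phenyl]-3-[4-(methoxymethoxy)-3-(3-methylbut-3-en-1-yl)phenyl]prop-2-en-1-one | O=C(/C=C/c1ccc(OCOC)c(CCC(C)=C)c1)c1c(O)c(OCOC)c(O)cc1OCOC | intermediate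
16 | (2S)-7-hydroxy-5,8-bis(methoxymethoxy)-2-[4-(methoxymethoxy)-3-(3-methylbut-3-en-1-yl)phenyl]-2,3-dihydro-4H-chromen-4-one | C=C(C)CCc1cc([C@@H]2CC(=O)c3c(OCOC)cc(O)c(OCOC)c3O2)ccc1OCOC | intermediate
17 | (2S)-5,7,8-trihydroxy-2-[4-hydroxy-3-(3-methylbut-3-en-1-yl)phenyl]-2,3-dihydro-4H-chromen-4-one | C=C(C)CCc1cc([C@@H]2CC(=O)c3c(O)cc(O)c(O)c3O2)ccc1O | target

**Summary**
Total step count: 9. Longest linear sequence: 6 steps (steps 1, 2, 3, 4, 8, 9).

**Steps most likely to fail**

Step 8. What may go wrong: insufficient face selectivity in the ring closure, loss of enantiomeric purity through reversible ring opening, or binding of the basic catalyst by the acidic 4′-hydroxyl; also protonation of the polyanion before acylation. Fallback: it sets out from chalcone 15, which is then isolated by chromatography after the first stage. Closure under thermodynamic conditions (NaOAc, EtOH, reflux) should give the racemic flavanone F1. Kinetic resolution by asymmetric transfer hydrogenation (Rh(III)–TsDPEN-type catalyst, HCO2H/Et3N, rt), a known reaction of racemic flavanones, should reduce the (2R)-ketone to the (2R,4R)-cis-flavan-4-ol F2 and leave the (2S)-ketone; the catalyst antipode is chosen so that (2R) is the fast-reacting enantiomer. The route is rejoined at 16.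

Step 9. What may go wrong: addition to or migration of the 1,1-disubstituted double bond under the Lewis-acidic conditions, ring opening at C2 with loss of configuration, or air oxidation of the trihydroxylated A ring. Fallback: the side chain is introduced after deprotection. It sets out from 8, which under the conditions of step 7 should give the bromo enamide F3. F3 and 6 under the conditions of step 8 (exactly 2.0 equiv t-BuLi, so that the aryl bromide of F3 is not exchanged) should give the protected bromoflavanone F4. The MOM ethers are then removed with HCl in MeOH, which is safe in the absence of the alkene, to give the bromo tetraphenol F5. A Negishi coupling with an excess of 10 (slow addition, Pd(OAc)2/SPhos, THF; the phenols are carried as zinc phenoxides) joins the C5 chain last. The route is rejoined at 17.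

Step 4. What may go wrong: over-bromination or oxidation of the very electron-rich resorcinol, and later incomplete halogen–metal exchange of the polyanion. Fallback: a halogen-free C-acylation by acyl migration. It sets out from 11 and 5. Doebner–Knoevenagel condensation of 11 with malonic acid (pyridine, piperidine, 90 °C) should give the cinnamic acid F6, and esterification with an excess of 5 (EDC, DMAP, CH2Cl2) the aryl mono-ester F7. Irradiation (300 nm, MeCN) triggers a photo-Fries rearrangement; the ortho and the para acyl shift lead to the same compound because of the twofold symmetry of the A-ring unit. The route is rejoined at chalcone 15, which enters the second stage of step 8.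

**Further compounds**
F1 | step 8 | rac-7-hydroxy-5,8-bis(methoxymethoxy)-2-[4-(methoxymethoxy)-3-(3-methylbut-3-en-1-yl)phenyl]-2,3-dihydro-4H-chromen-4-one | C=C(C)CCc1cc(C2CC(=O)c3c(OCOC)cc(O)c(OCOC)c3O2)ccc1OCOC
F2 | step 8 | (2R,4R)-5,8-bis(methoxymethoxy)-2-[4-(methoxymethoxy)-3-(3-methylbut-3-en-1-yl)phenyl]-3,4-dihydro-2H-chromene-4,7-diol | C=C(C)CCc1cc([C@H]2C[C@@H](O)c3c(OCOC)cc(O)c(OCOC)c3O2)ccc1OCOC
F3 | step 9 | (2E)-3-[3-bromo-4-(methoxymethoxy)phenyl]-N-methoxy-N-methylprop-2-enamide | CON(C)C(=O)/C=C/c1ccc(OCOC)c(Br)c1
F4 | step 9 | (2S)-2-[3-bromo-4-(methoxymethoxy)phenyl]-7-hydroxy-5,8-bis(methoxymethoxy)-2,3-dihydro-4H-chromen-4-one | Brc1cc([C@@H]2CC(=O)c3c(OCOC)cc(O)c(OCOC)c3O2)ccc1OCOC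
F5 | step 9 | (2S)-2-(3-bromo-4-hydroxyphenyl)-5,7,8-trihydroxy-2,3-dihydro-4H-chromen-4-one | Brc1cc([C@@H]2CC(=O)c3c(O)cc(O)c(O)c3O2)ccc1O
F6 | step 4 | (2E)-3-[4-(methoxymethoxy)-3-(3-methylbut-3-en-1-yl)phenyl]prop-2-enoic acid | OC(=O)/C=C/c1ccc(OCOC)c(CCC(C)=C)c1
F7 | step 4 | 3-hydroxy-2,5-bis(methoxymethoxy)phenyl (2E)-3-[4-(methoxymethoxy)-3-(3-methylbut-3-en-1-yl)phenyl]prop-2-enoate | O=C(/C=C/c1ccc(OCOC)c(CCC(C)=C)c1)Oc1cc(OCOC)cc(O)c1OCOC
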